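**Retrosynthetic overview**
1. Dihydropyranone (last ring): acid cyclodehydration of a δ-hydroxy-β-diketone carried on C3 of the coumarin.
2. Coumarin ring (second): Knoevenagel/translactonisation of salicylaldehyde 9 with 4-hydroxy-2-pyranone 15; the pyranone ring, made first, is sacrificed and supplies C2, C3 and the diketone.
3. Aldehyde 9: aryl Grignard opening of (2R,3R)-2,3-epoxybutane (sets benzylic R), Mitsunobu inversion (sets carbinol S), Rieche formylation, demethylation.
4. Pyranone 15: methyl (R)-3-hydroxybutanoate (source of the pyranone stereocentre) acylates the methyl acetoacetate dianion, then enol-lactonisation.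
5. Ring order: 2-pyranone → coumarin lactone → dihydropyranone.

Assumption: 5-bromo-1,3-dimethoxy-2-methylbenzene (1) is taken as a catalogue building block (TBS = tert-butyldimethylsilyl).

**Route**

Step 1
Reactants: 1 5-bromo-1,3-dimethoxy-2-methylbenzene
Product: 3 1-bromo-3,5-dimethoxy-2,4-dimethylbenzene, via aryllithium 2 (not isolated)
Conditions: LDA (commercial solution, 1.1 equiv), THF, −78 °C, 1 h; MeI, −78 °C → rt
Reagents that add atoms: iodomethane, CI
Why: Directed ortho-lithiation at the ring C–H flanked by Br and OMe (the most acidic site; the 2-bromo-6-methoxyaryllithium should hold at −78 °C), followed by SN2 methylation with MeI.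

Step 2
Reactants: 3 1-bromo-3,5-dimethoxy-2,4-dimethylbenzene; 4 (2R,3R)-2,3-dimethyloxirane (trans-2,3-epoxybutane)
Product: 6 (2R,3R)-3-(3,5-dimethoxy-2,4-dimethylphenyl)butan-2-ol, via Grignard reagent 5 (not isolated)
Conditions: Mg, THF, reflux; CuI (10 mol%), 4 (1.3 equiv), −30 → 0 °C; H2O work-up
Reagents that add atoms: none
Why: Copper-catalysed SN2 opening of the C2-symmetric trans-epoxide by the aryl Grignard inverts the attacked carbon, which sets the benzylic (R) centre, while the untouched carbinol stays (R) (erythro product).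

Step 3
Reactants: 6 (2R,3R)-3-(3,5-dimethoxy-2,4-dimethylphenyl)butan-2-ol
Product: 7 (2S,3R)-3-(3,5-dimethoxy-2,4-dimethylphenyl)butan-2-yl 4-nitrobenzoate
Conditions: 4-O2NC6H4CO2H, PPh3, DIAD, THF, 0 °C → rt
Reagents that add atoms: 4-nitrobenzoic acid, O=C(O)c1ccc(cc1)[N+](=O)[O-]
Why: Mitsunobu reaction, in which SN2 displacement of the alkoxyphosphonium by the carboxylate inverts the carbinol to (S) and gives the threo (2S,3R) pair; the ester then serves as the O-protecting group.

Step 4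
Reactants: 7 (2S,3R)-3-(3,5-dimethoxy-2,4-dimethylphenyl)butan-2-yl 4-nitrobenzoate
Product: 8 (2S,3R)-3-(2-formyl-3,5-dimethoxy-4,6-dimethylphenyl)butan-2-yl 4-nitrobenzoate
Conditions: Cl2CHOMe, TiCl4, CH2Cl2, −78 → 0 °C; H2O
Reagents that add atoms: dichloromethyl methyl ether, COC(Cl)Cl; water, O
Why: Rieche formylation (Friedel–Crafts type) at the only free ring position, which is ortho/para to the two methoxy groups; the ester keeps the side-chain oxygen from forming a lactol with the new aldehyde.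

Step 5
Reactants: 8 (2S,3R)-3-(2-formyl-3,5-dimethoxy-4,6-dimethylphenyl)butan-2-yl 4-nitrobenzoate
Product: 9 (2S,3R)-3-(2-formyl-3,5-dihydroxy-4,6-dimethylphenyl)butan-2-yl 4-nitrobenzoate
Conditions: BBr3 (3.5 equiv), CH2Cl2, −78 → 0 °C; H2O
Reagents that add atoms: none
Why: Lewis-acid aryl methyl ether cleavage, fast for both the ortho-carbonyl and the di-ortho-substituted methoxy group, while the electron-poor benzoate and the aldehyde survive at low temperature.

Step 6
Reactants: 10 methyl (3R)-3-hydroxybutanoate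
Product: 11 methyl (3R)-3-[(tert-butyldimethylsilyl)oxy]butanoate
Conditions: TBSCl, imidazole, DMF, rt
Reagents that add atoms: tert-butyldimethylsilyl chloride, CC(C)(C)[Si](C)(C)Cl
Why: Standard O-silylation of the secondary alcohol; the stereocentre is not touched.

Step 7
Reactants: 11 methyl (3R)-3-[(tert-butyldimethylsilyl)oxy]butanoate; 12 methyl acetoacetate
Product: 14 methyl (7R)-7-[(tert-butyldimethylsilyl)oxy]-3,5-dioxooctanoate, via dianion 13 (not isolated)
Conditions: 12 (2.2 equiv), NaH, THF, 0 °C; n-BuLi, 0 °C; 11, 0 °C → rt; aq. HCl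
Reagents that add atoms: none
Why: Claisen-type acylation of the acetoacetate dianion at its γ-carbon by the ester (Huckin–Weiler); excess dianion absorbs the acidic product and the β-stereocentre is untouched.

Step 8
Reactants: 14 methyl (7R)-7-[(tert-butyldimethylsilyl)oxy]-3,5-dioxooctanoate
Product: 15 6-[(2R)-2-[(tert-butyldimethylsilyl)oxy]propyl]-4-hydroxy-2H-pyran-2-one
Conditions: DBU (1.2 equiv), toluene, 80 °C
Reagents that add atoms: none
Why: Base-mediated enol-lactonisation of the 3,5-dioxo ester (C5 enol oxygen onto the ester) gives the 4-hydroxy-2-pyranone, which masks triketide C4 so that only pyranone C3 is nucleophilic.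

Step 9
Reactants: 9 (2S,3R)-3-(2-formyl-3,5-dihydroxy-4,6-dimethylphenyl)butan-2-yl 4-nitrobenzoate; 15 6-[(2R)-2-[(tert-butyldimethylsilyl)oxy]propyl]-4-hydroxy-2H-pyran-2-one
Product: 17 3-[(5R)-5-[(tert-butyldimethylsilyl)oxy]-3-oxohexanoyl]-7-hydroxy-6,8-dimethyl-5-[(2R,3S)-3-(4-nitrobenzoyloxy)butan-2-yl]-2H-chromen-2-one, via Knoevenagel adduct 16 (not isolated)
Conditions: piperidine (0.2 equiv), AcOH (0.2 equiv), EtOH, reflux
Reagents that add atoms: none
Why: Knoevenagel condensation at pyranone C3 followed by translactonisation, in which the ortho-phenol attacks the pyranone lactone carbonyl, opens it to the β-diketone and closes the aromatic coumarin (the pathway by which salicylaldehydes and triacetic acid lactone give 3-acetoacetylcoumarins).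

Step 10
Reactants: 17 3-[(5R)-5-[(tert-butyldimethylsilyl)oxy]-3-oxohexanoyl]-7-hydroxy-6,8-dimethyl-5-[(2R,3S)-3-(4-nitrobenzoyloxy)butan-2-yl]-2H-chromen-2-one
Product: 20 7-hydroxy-5-[(2R,3S)-3-hydroxybutan-2-yl]-6,8-dimethyl-3-[(2R)-2-methyl-4-oxo-3,4-dihydro-2H-pyran-6-yl]-2H-chromen-2-one (target), via hydroxy diketone 18 (not isolated), via dihydroxy diketone 19 (not isolated)
Conditions: K2CO3 (4 equiv), MeOH, 0 °C → rt; then 6 M aq. HCl to pH 1, rt → 40 °C
Reagents that add atoms: none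
Why: Base-catalysed transesterification frees the side-chain alcohol, then acid removes the silyl ether and the δ-hydroxy-β-diketone closes by six-membered hemiketalisation/dehydration to the 2,3-dihydro-4H-pyran-4-one; no C–O bond at a stereocentre is broken.

**Compound list**
1 | 5-bromo-1,3-dimethoxy-2-methylbenzene | COc1cc(Br)cc(OC)c1C | starting material
2 | (6-bromo-2,4-dimethoxy-3-methylphenyl)lithium | COc1cc(Br)c([Li])c(OC)c1C | intermediate
3 | 1-bromo-3,5-dimethoxy-2,4-dimethylbenzene | COc1cc(Br)c(C)c(OC)c1C | intermediate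
4 | (2R,3R)-2,3-dimethyloxirane | C[C@H]1O[C@@H]1C | starting material
5 | (3,5-dimethoxy-2,4-dimethylphenyl)magnesium bromide | COc1cc([Mg]Br)c(C)c(OC)c1C | intermediate
6 | (2R,3R)-3-(3,5-dimethoxy-2,4-dimethylphenyl)butan-2-ol | COc1cc([C@@H](C)[C@@H](C)O)c(C)c(OC)c1C | intermediate
7 | (2S,3R)-3-(3,5-dimethoxy-2,4-dimethylphenyl)butan-2-yl 4-nitrobenzoate | COc1cc([C@@H](C)[C@H](C)OC(=O)c2ccc(cc2)[N+](=O)[O-])c(C)c(OC)c1C | intermediate
8 | (2S,3R)-3-(2-formyl-3,5-dimethoxy-4,6-dimethylphenyl)butan-2-yl 4-nitrobenzoate | COc1c(C)c(OC)c(C=O)c([C@@H](C)[C@H](C)OC(=O)c2ccc(cc2)[N+](=O)[O-])c1C | intermediate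
9 | (2S,3R)-3-(2-formyl-3,5-dihydroxy-4,6-dimethylphenyl)butan-2-yl 4-nitrobenzoate | Cc1c(O)c(C)c(O)c(C=O)c1[C@@H](C)[C@H](C)OC(=O)c1ccc(cc1)[N+](=O)[O-] | intermediate
10 | methyl (3R)-3-hydroxybutanoate | C[C@@H](O)CC(=O)OC | starting material
11 | methyl (3R)-3-[(tert-butyldimethylsilyl)oxy]butanoate | C[C@@H](O[Si](C)(C)C(C)(C)C)CC(=O)OC | intermediate
12 | methyl acetoacetate (methyl 3-oxobutanoate) | CC(=O)CC(=O)OC | starting material
13 | methyl acetoacetate dianion (sodium lithium salt) | [Na+].[Li+].[CH2-]C(=O)[CH-]C(=O)OC | intermediate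
14 | methyl (7R)-7-[(tert-butyldimethylsilyl)oxy]-3,5-dioxooctanoate | C[C@@H](O[Si](C)(C)C(C)(C)C)CC(=O)CC(=O)CC(=O)OC | intermediate
15 | 6-[(2R)-2-[(tert-butyldimethylsilyl)oxy]propyl]-4-hydroxy-2H-pyran-2-one | C[C@@H](O[Si](C)(C)C(C)(C)C)Cc1cc(O)cc(=O)o1 | intermediate
16 | 6-[(2R)-2-[(tert-butyldimethylsilyl)oxy]propyl]-3-{[2,4-dihydroxy-3,5-dimethyl-6-[(2R,3S)-3-(4-nitrobenzoyloxy)butan-2-yl]phenyl]methylidene}-2H-pyran-2,4(3H)-dione (alkene geometry not defined) | C[C@@H](O[Si](C)(C)C(C)(C)C)CC1=CC(=O)C(=Cc2c(O)c(C)c(O)c(C)c2[C@@H](C)[C@H](C)OC(=O)c2ccc(cc2)[N+](=O)[O-])C(=O)O1 | intermediate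
17 | 3-[(5R)-5-[(tert-butyldimethylsilyl)oxy]-3-oxohexanoyl]-7-hydroxy-6,8-dimethyl-5-[(2R,3S)-3-(4-nitrobenzoyloxy)butan-2-yl]-2H-chromen-2-one | Cc1c(O)c(C)c2oc(=O)c(C(=O)CC(=O)C[C@@H](C)O[Si](C)(C)C(C)(C)C)cc2c1[C@@H](C)[C@H](C)OC(=O)c1ccc(cc1)[N+](=O)[O-] | intermediate
18 | 3-[(5R)-5-[(tert-butyldimethylsilyl)oxy]-3-oxohexanoyl]-7-hydroxy-5-[(2R,3S)-3-hydroxybutan-2-yl]-6,8-dimethyl-2H-chromen-2-one | Cc1c(O)c(C)c2oc(=O)c(C(=O)CC(=O)C[C@@H](C)O[Si](C)(C)C(C)(C)C)cc2c1[C@@H](C)[C@H](C)O | intermediate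
19 | 7-hydroxy-5-[(2R,3S)-3-hydroxybutan-2-yl]-3-[(5R)-5-hydroxy-3-oxohexanoyl]-6,8-dimethyl-2H-chromen-2-one | Cc1c(O)c(C)c2oc(=O)c(C(=O)CC(=O)C[C@@H](C)O)cc2c1[C@@H](C)[C@H](C)O | intermediate
20 | 7-hydroxy-5-[(2R,3S)-3-hydroxybutan-2-yl]-6,8-dimethyl-3-[(2R)-2-methyl-4-oxo-3,4-dihydro-2H-pyran-6-yl]-2H-chromen-2-one (CNP0291478.1) | Cc1c(O)c(C)c2oc(=O)c(C3=CC(=O)C[C@@H](C)O3)cc2c1[C@@H](C)[C@H](C)O | target

**Totals**
Total step count: 10. Longest linear sequence: 7 steps (steps 1–5, 9, 10); the pyranone branch (steps 6–8) joins at step 9.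

**Steps most likely to fail, with fallbacks**

Step 9 (hindered 2,6-disubstituted salicylaldehyde; 2:1 pyranone adducts or incomplete translactonisation are possible). The fallback sets out from 9 and comes back at 17. It builds the coumarin first and attaches the chain afterwards. Knoevenagel condensation of 9 with methyl acetoacetate 12 (piperidine/AcOH, EtOH, reflux) gives 3-acetyl-7-hydroxy-6,8-dimethyl-5-[(2R,3S)-3-(4-nitrobenzoyloxy)butan-2-yl]-2H-chromen-2-one F2. In parallel, ester 11 is converted with MeNHOMe·HCl/i-PrMgCl (THF, −20 °C) into (3R)-3-[(tert-butyldimethylsilyl)oxy]-N-methoxy-N-methylbutanamide F3. The phenoxide/methyl-ketone dianion of F2 (LiHMDS, 3 equiv, THF, −78 °C; the 7-phenoxide deactivates C4 towards self-addition) is then C-acylated by F3 in a crossed Claisen reaction to give 17.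

Step 10 (base on the 3-acylcoumarin/β-diketone before the acid stage: retro-Claisen, lactone opening or β-elimination could compete). The fallback sets out from 9 and comes back at 18, so that no base is used once the coumarin exists. The ester of 9 is cleaved first (K2CO3, MeOH, 0 °C). The freed hydroxy aldehyde closes to the lactol (3S,4R)-3,4,5,7-tetramethyl-3,4-dihydro-1H-isochromene-1,6,8-triol F4 (C1 epimers, in equilibrium with the open aldehyde/quinone methide). F4 is condensed with 15 (piperidinium acetate, EtOH, reflux): addition of pyranone C3 at C1, translactonisation by the 8-OH and β-elimination of the ring oxygen give 18 directly. Only the acid stage of step 10 then remains.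

Step 1 (the ortho-bromoaryllithium may lose LiBr to an aryne, or lateral lithiation of the methyl between the two methoxy groups may compete). The fallback sets out from 1 and comes back at 3. It replaces deprotonation by electrophilic substitution. Vilsmeier–Haack formylation of 1 (POCl3, DMF, 0 → 80 °C) at one of the two equivalent activated positions gives 6-bromo-2,4-dimethoxy-3-methylbenzaldehyde F1. Ionic hydrogenation (Et3SiH, TFA, rt) then reduces the formyl group to methyl and gives 3.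

**Further compounds**
F1 | step 1 | 6-bromo-2,4-dimethoxy-3-methylbenzaldehyde | COc1cc(Br)c(C=O)c(OC)c1C
F2 | step 9 | 3-acetyl-7-hydroxy-6,8-dimethyl-5-[(2R,3S)-3-(4-nitrobenzoyloxy)butan-2-yl]-2H-chromen-2-one | CC(=O)c1cc2c([C@@H](C)[C@H](C)OC(=O)c3ccc(cc3)[N+](=O)[O-])c(C)c(O)c(C)c2oc1=O
F3 | step 9 | (3R)-3-[(tert-butyldimethylsilyl)oxy]-N-methoxy-N-methylbutanamide | C[C@@H](O[Si](C)(C)C(C)(C)C)CC(=O)N(C)OC
F4 | step 10 | (3S,4R)-3,4,5,7-tetramethyl-3,4-dihydro-1H-isochromene-1,6,8-triol (lactol, C1 epimers) | OC1O[C@@H](C)[C@H](C)c2c(C)c(O)c(C)c(O)c12
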